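## Analysis of the target

Numbering used throughout: the chain runs from C1 (CH3 of the ethyl ketone) to C15 (CH3 of the propenyl group); the branches are 6-CH2OH, 8-CH2OH, 10-CH3 and 12-CH3. PMB = 4-methoxybenzyl.

Myriaporone 4 (23) is an open C15 chain whose only ring is the oxirane C10–C11–O. It carries ketones at C3 and C7, four hydroxyls and a (13Z)-olefin. The seven stereocentres are 5S, 6S, 8R, 9S, 10R, 11S and 12S.

The feature the strategy uses is the array C5(OH)–C6(CH2OH)–C7(=O)–C8(CH2OH)–C9(OH). Its relative configuration is 5,6-anti, 6,8-syn, 8,9-anti, so the array is its own mirror image through the C7=O bond (pseudo-meso), and C6–C7–C8 with the two CH2O carbons is a symmetric five-carbon ketone.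

On the oxirane, C9 and C12 are cis, so the ring maps onto a (10Z)-trisubstituted olefin. The C9 hydroxyl and the oxirane oxygen are threo.

Sensitive points:
- C6 and C8 are epimerisable, and every hydroxyl is β to a ketone (retro-aldol, dehydration).
- The 2,3-epoxy alcohol sits next to 8-CH2OH (acid-triggered ring opening, base-triggered epoxide migration).
- 6-CH2OH adds reversibly to C3=O.

The difficulty is to set seven centres on a flexible chain from one distant chiral-pool centre (C12), with two labile centres and an oxirane that must be cis and threo beside a second olefin.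

## Retrosynthetic reasoning

**23 ⇒ 22 (two O–CH2Ar bonds).** The two primary hydroxyls stay masked to the end. Free, they would form hemiketals and could attack the oxirane. As benzyl-type ethers they are also what the key step needs for face control. The forward step must be neutral and oxidative.

**22 ⇒ 21 (C10–O and C11–O).** The oxirane is the most acid-sensitive group, so it is made after all acid and Lewis-acid steps. Both its centres can be read from C9: a cis oxirane means a (10Z)-olefin, and threo means delivery of oxygen from the face of the C9 hydroxyl. The forward step must prefer the trisubstituted allylic olefin over the (13Z)-olefin.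

**21 ⇒ 20 (masking of C3=O and C5–OH).** With C3 as a ketal, only C7 is enolisable in the key step. With C5–O as a silyl ether, that arm is bulky and non-chelating. Both masks come off together before the oxirane exists.

**20 ⇒ 10 + 17 (C8–C9, the key cut).** The chain is cut beside C7 into a C1–C8 ketone and a C9–C15 enal of similar size. One aldol forms the last skeletal bond and sets C8 and C9. C9 follows from the enolate geometry; C8 is relayed from C6 across the carbonyl. A cut at C9–C10, or an aldol onto an aldehyde that already carries the oxirane, would fight the polar Felkin preference, which leads to the erythro relation.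

**10 ⇒ 9 ⇒ 3 + 6 (C5–C6).** The same reaction type is used on the other side of the same carbonyl. Ketone 3 is symmetric, so both halves of the pseudo-meso array come from one unit. This first aldol has no substrate bias; it is the only reagent-controlled enantioselective step and is run on cheap achiral material. Ketone 3 comes from triol 1 through 2; aldehyde 6 comes from keto ester 4 through 5.

**17 ⇒ 16 ⇒ 15 ⇒ 14 ⇒ 13 ⇒ 12 ⇒ 11.** The (10Z)-olefin comes from a (Z)-selective phosphonate olefination of aldehyde 14, followed by redox adjustment. C12 comes from the chiral pool: the C12–C13 bond is made by SN2 displacement with inversion on lactate triflate 12 by a (Z)-alkenyl cuprate.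

## Alternatives that were turned down

**Alternative 1:** the textbook route, linear chain growth from 17 by three separate stereocontrolled aldols.
- Disconnection: C8–C9 first, then C6–C7, then C4–C5.
- Forward key steps: an auxiliary anti-aldol of a 3-(PMB-oxy)propanoyl unit with 17, reduced to diol A1; oxidation at C7 and a second such aldol; finally an acetate-type methyl ketone aldol.
- Why turned down: each aldol brings auxiliary removal, redox and protecting-group steps. C7 must travel as a protected carbinol, distinguishable from C5–OH and C9–OH, and be oxidised late. The longest sequence would be roughly twice as long. The last aldol uses an unsubstituted enolate and has only weak 1,2-induction for C5. The mirror relation of the two halves is not used.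

**Alternative 2:** a ring template with silicon as a masked pair of hydroxyls.
- Disconnection: the two CH2O carbons are tied through silicon in silacyclohexanone A2.
- Forward key steps: two aldols on the ring enolate, then Tamao–Fleming oxidation of both Si–C bonds.
- Why turned down: the ring enolate is necessarily (E), which gives anti aldols. But the second aldol should occur by axial attack anti to the substituent already present, giving the 3,5-trans adduct A3, the pseudo-C2 array. The target corresponds to 3,5-cis. Epimerising to cis would turn one anti relation into syn. Oxidising two Si–C(sp3) bonds of a diphenylsilane also needs strong acid or an electrophile and then basic peroxide, which the allylic alcohol, the olefins and the β-hydroxy ketones would not survive.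

**Alternative 3:** isoxazoline as a masked aldol.
- Disconnection: C7–C8 and C9–O.
- Forward key step: [3+2] cycloaddition of nitrile oxide A5 to the C8=C9 bond of triene A6 to give isoxazoline A4, then N–O reduction.
- Why turned down: in A6 the C8=C9 bond is 1,2-disubstituted and conjugated to C10=C11, with no allylic hydroxyl for a magnesium-alkoxide-directed addition. Neither regiochemistry, site nor face is secured. A5 has an epimerisable α-centre and dimerises easily. The N–O cleavage (H2 over Raney Ni, or Mo(CO)6) meets two olefins and two benzyl ethers. A5 still needs the C5–C6 aldol, so no step is saved.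

Key step: step 13

Remark (assumption): the (−)-menthone-derived bromoborane of step 5 is taken to induce the (S,S) sense with ketone 3; if a trial shows the opposite sense, its antipode from (+)-menthone is used instead and nothing else changes. The reagent is made separately from menthone (methylenation, hydroboration with H2BBr·SMe2) and is not counted.

Remark: in solution 23 equilibrates with its six-membered hemiketal (6-CH2OH onto C3=O); the route is written for the open form.

## Steps

Step 1
Reactants: 1 pentane-1,3,5-triol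
Product: 2 1,5-bis[(4-methoxybenzyl)oxy]pentan-3-ol
Conditions: NaH (2 equiv), PMBCl (2 equiv), Bu4NI (cat.), DMF, −20 → 0 °C
Reagents that add atoms: 4-methoxybenzyl chloride, COc1ccc(CCl)cc1
Why: Williamson etherification; the two primary alkoxides are less hindered and should react before the flanked secondary one, so the 1,5-diether should dominate and the mono- and tri-ethers are removed by chromatography.

Step 2
Reactants: 2 1,5-bis[(4-methoxybenzyl)oxy]pentan-3-ol
Product: 3 1,5-bis[(4-methoxybenzyl)oxy]pentan-3-one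
Conditions: Dess–Martin periodinane, NaHCO3, CH2Cl2, rt
Reagents that add atoms: none
Why: Dess–Martin oxidation of the secondary alcohol under buffered conditions; no stereocentre is involved and the β-alkoxy ketone sees no base that could cause β-elimination.

Step 3
Reactants: 4 ethyl 3-oxopentanoate
Product: 5 ethyl 2-(2-ethyl-1,3-dioxolan-2-yl)acetate
Conditions: ethane-1,2-diol, TsOH·H2O (cat.), toluene, reflux, water separator
Reagents that add atoms: ethane-1,2-diol, OCCO
Why: Acid-catalysed ketalisation with azeotropic removal of water; the ketone reacts and the ester does not, and the ketal masks C3 so that only C7 is enolisable later.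

Step 4
Reactants: 5 ethyl 2-(2-ethyl-1,3-dioxolan-2-yl)acetate
Product: 6 2-(2-ethyl-1,3-dioxolan-2-yl)acetaldehyde
Conditions: i-Bu2AlH, CH2Cl2, −78 °C; aq. potassium sodium tartrate
Reagents that add atoms: none
Why: Partial ester reduction at −78 °C through the stable aluminium hemiacetal; the β-ketal aldehyde is used crude.

Step 5
Reactants: 3 1,5-bis[(4-methoxybenzyl)oxy]pentan-3-one, 6 2-(2-ethyl-1,3-dioxolan-2-yl)acetaldehyde
Product: 9 (4S,5S)-6-(2-ethyl-1,3-dioxolan-2-yl)-5-hydroxy-1-[(4-methoxybenzyl)oxy]-4-{[(4-methoxybenzyl)oxy]methyl}hexan-3-one, via enol borinate 7 (not isolated), via boron aldolate 8 (not isolated)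
Conditions: L2BBr (L = [(1S,2S,5R)-2-isopropyl-5-methylcyclohexyl]methyl), Et3N, CH2Cl2/Et2O, −78 °C; 6, −78 → −30 °C; MeOH, pH 7 buffer, H2O2, 0 °C
Reagents that add atoms: none
Why: Enantioselective boron aldol: the bulky dialkylboron bromide with Et3N should give the (E)-enol borinate 7 of the symmetric ketone, and the chair Zimmerman–Traxler transition state gives the anti relation (C5/C6 of the target). The menthone-derived ligands choose the aldehyde face and so set both centres as (S,S); the covalent B–O bond keeps the β-alkoxy enolate from eliminating, as in boron aldols of 3-(benzyloxy)propanoyl derivatives.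

Step 6
Reactants: 9 (4S,5S)-6-(2-ethyl-1,3-dioxolan-2-yl)-5-hydroxy-1-[(4-methoxybenzyl)oxy]-4-{[(4-methoxybenzyl)oxy]methyl}hexan-3-one
Product: 10 (4S,5S)-6-(2-ethyl-1,3-dioxolan-2-yl)-1-[(4-methoxybenzyl)oxy]-4-{[(4-methoxybenzyl)oxy]methyl}-5-[(triethylsilyl)oxy]hexan-3-one
Conditions: Et3SiOTf, 2,6-lutidine, CH2Cl2, −78 °C
Reagents that add atoms: triethylsilyl trifluoromethanesulfonate, CC[Si](CC)(CC)OS(=O)(=O)C(F)(F)F
Why: Low-temperature silylation of the β-hydroxy ketone without retro-aldol; the silyl ether blocks boron chelation in step 13 and makes this arm the bulky, weakly basic one.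

Step 7
Reactants: 11 ethyl (S)-lactate
Product: 12 ethyl (2S)-2-{[(trifluoromethyl)sulfonyl]oxy}propanoate
Conditions: Tf2O, 2,6-lutidine, CH2Cl2, −20 → 0 °C
Reagents that add atoms: trifluoromethanesulfonic anhydride, FC(F)(F)S(=O)(=O)OS(=O)(=O)C(F)(F)F
Why: O-Sulfonylation of the α-hydroxy ester with a hindered base; the C–O bond is untouched, so configuration is retained.

Step 8
Reactants: 12 ethyl (2S)-2-{[(trifluoromethyl)sulfonyl]oxy}propanoate
Product: 13 ethyl (2S,3Z)-2-methylpent-3-enoate
Conditions: (Z)-1-bromopropene, Li (0.5% Na), Et2O, −15 °C; CuI, −40 °C; then 12, −78 → −40 °C; aq. NH4Cl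
Reagents that add atoms: (Z)-1-bromopropene, C/C=C\Br
Why: SN2 displacement of an α-triflyloxy ester by a lithium dialkenylcuprate (monovalent copper) with inversion at carbon should give the (S)-ester; (Z)-propenyllithium keeps its geometry at low temperature and the cuprate transfers it with retention. This sets C12 from the chiral pool.

Step 9
Reactants: 13 ethyl (2S,3Z)-2-methylpent-3-enoate
Product: 14 (2S,3Z)-2-methylpent-3-enal
Conditions: i-Bu2AlH, CH2Cl2, −78 °C; MeOH, then aq. potassium sodium tartrate, 0 °C; cold solution used at once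
Reagents that add atoms: none
Why: Partial reduction at −78 °C; the α-centre is allylic and α to the carbonyl, so the aldehyde is kept cold, not chromatographed and used immediately to avoid epimerisation or conjugation.

Step 10
Reactants: 14 (2S,3Z)-2-methylpent-3-enal
Product: 15 ethyl (2Z,4S,5Z)-2,4-dimethylhepta-2,5-dienoate
Conditions: ethyl 2-[bis(2,2,2-trifluoroethoxy)phosphoryl]propanoate, KN(SiMe3)2, 18-crown-6, THF, −78 °C
Reagents that add atoms: ethyl 2-[bis(2,2,2-trifluoroethoxy)phosphoryl]propanoate, CCOC(=O)C(C)P(=O)(OCC(F)(F)F)OCC(F)(F)F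
Why: Still–Gennari olefination: the electron-poor phosphonate under dissociating conditions eliminates fast from the kinetic adduct and should give the (2Z)-enoate. The pre-formed, weakly basic phosphonate anion should leave the α-centre of 14 untouched.

Step 11
Reactants: 15 ethyl (2Z,4S,5Z)-2,4-dimethylhepta-2,5-dienoate
Product: 16 (2Z,4S,5Z)-2,4-dimethylhepta-2,5-dien-1-ol
Conditions: i-Bu2AlH (2.2 equiv), CH2Cl2, −78 °C; aq. potassium sodium tartrate
Reagents that add atoms: none
Why: 1,2-Reduction of the enoate to the allylic alcohol; hydride does not touch the olefins, so both (Z)-geometries are retained.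

Step 12
Reactants: 16 (2Z,4S,5Z)-2,4-dimethylhepta-2,5-dien-1-ol
Product: 17 (2Z,4S,5Z)-2,4-dimethylhepta-2,5-dienal
Conditions: Dess–Martin periodinane, NaHCO3, CH2Cl2, 0 °C; used directly
Reagents that add atoms: none
Why: Buffered Dess–Martin oxidation gives the (Z)-enal without the acid or base that would isomerise it to the (E)-isomer.

Step 13
Reactants: 10 (4S,5S)-6-(2-ethyl-1,3-dioxolan-2-yl)-1-[(4-methoxybenzyl)oxy]-4-{[(4-methoxybenzyl)oxy]methyl}-5-[(triethylsilyl)oxy]hexan-3-one, 17 (2Z,4S,5Z)-2,4-dimethylhepta-2,5-dienal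
Product: 20 (5S,6S,8R,9S,10Z,12S,13Z)-3,3-(ethylenedioxy)-9-hydroxy-6,8-bis{[(4-methoxybenzyl)oxy]methyl}-10,12-dimethyl-5-[(triethylsilyl)oxy]pentadeca-10,13-dien-7-one (target numbering), via enol borinate 18 (not isolated), via boron aldolate 19 (not isolated)
Conditions: (c-C6H11)2BCl, Et3N, Et2O, 0 °C; 17, −78 → −20 °C; MeOH, pH 7 buffer, H2O2, 0 °C
Reagents that add atoms: none
Why: Boron-mediated anti-aldol of an α-stereogenic ketone; the closest known type is the aldol of (E)-enol dicyclohexylborinates of α-chiral β-benzyloxy ethyl ketones. (c-C6H11)2BCl/Et3N should deprotonate the unbranched C8 methylene (the tertiary C6–H is hindered) to give the (E)-enol borinate 18, which adds to 17 through a chair Zimmerman–Traxler transition state. No ring is closed; the step forms the C8–C9 bond and completes the C1–C15 skeleton from two fragments of similar size. C9 is set relative to C8 (anti) by the (E)-enolate geometry in the chair. C8 is set relative to C6 by the C6 centre: with C6–H eclipsing the enolate double bond (allylic 1,3-strain), the aldehyde should approach the face carrying the CH2OPMB arm and avoid the bulky CH(OSiEt3) arm, the roles played by the benzyloxymethyl and methyl groups in the model ketones. This gives the 6,8-syn relation and hence the pseudo-meso anti/syn/anti array (8R,9S). The selectivity needed is enolate π-face selectivity, and it is secured by pairing a benzyl-type ether on 6-CH2O with a silyl ether on C5–O. C12 is remote and should not interfere, and the non-enolisable (Z)-enal is consumed below −20 °C, which should preserve both (Z)-olefins.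

Step 14
Reactants: 20 (5S,6S,8R,9S,10Z,12S,13Z)-3,3-(ethylenedioxy)-9-hydroxy-6,8-bis{[(4-methoxybenzyl)oxy]methyl}-10,12-dimethyl-5-[(triethylsilyl)oxy]pentadeca-10,13-dien-7-one
Product: 21 (5S,6S,8R,9S,10Z,12S,13Z)-5,9-dihydroxy-6,8-bis{[(4-methoxybenzyl)oxy]methyl}-10,12-dimethylpentadeca-10,13-diene-3,7-dione
Conditions: HCl (1 M aq.), THF, 0 °C → rt
Reagents that add atoms: water, O
Why: Aqueous acid hydrolyses the dioxolane (the new C3 carbonyl oxygen comes from water) and the triethylsilyl ether in one operation. The PMB ethers are stable, and the C9 allylic alcohol lies β to the C7 carbonyl, which disfavours ionisation.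

Step 15
Reactants: 21 (5S,6S,8R,9S,10Z,12S,13Z)-5,9-dihydroxy-6,8-bis{[(4-methoxybenzyl)oxy]methyl}-10,12-dimethylpentadeca-10,13-diene-3,7-dione
Product: 22 (5S,6S,8R,9S,10R,11S,12S,13Z)-10,11-epoxy-5,9-dihydroxy-6,8-bis{[(4-methoxybenzyl)oxy]methyl}-10,12-dimethylpentadec-13-ene-3,7-dione
Conditions: mCPBA (1.1 equiv), NaHCO3, CH2Cl2, −20 → 0 °C
Reagents that add atoms: 3-chloroperoxybenzoic acid, OOC(=O)c1cccc(Cl)c1
Why: Hydroxyl-directed peracid epoxidation: in the conformer of least allylic 1,3-strain (C9–H eclipsing the (Z)-olefin) the hydrogen-bonded peracid is delivered to the face of the C9 hydroxyl, giving the threo epoxy alcohol (10R,11S). Syn addition to the (10Z)-olefin makes C9 and C12 cis on the oxirane, and the trisubstituted, hydroxyl-activated olefin should react well before the isolated (13Z)-olefin.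

Step 16
Reactants: 22 (5S,6S,8R,9S,10R,11S,12S,13Z)-10,11-epoxy-5,9-dihydroxy-6,8-bis{[(4-methoxybenzyl)oxy]methyl}-10,12-dimethylpentadec-13-ene-3,7-dione
Product: 23 myriaporone 4, (5S,6S,8R,9S,10R,11S,12S,13Z)-10,11-epoxy-5,9-dihydroxy-6,8-bis(hydroxymethyl)-10,12-dimethylpentadec-13-ene-3,7-dione
Conditions: DDQ (2.6 equiv), CH2Cl2/pH 7 phosphate buffer (10:1), 0 °C
Reagents that add atoms: none
Why: Oxidative cleavage of both PMB ethers by DDQ in wet, buffered medium (hydride abstraction, then hydrolysis of the oxocarbenium ion). The neutral conditions should spare the epoxy alcohol, the β-hydroxy ketones and the epimerisable C6 and C8.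

## Compound list

1 | pentane-1,3,5-triol | OCCC(O)CCO | starting material
2 | 1,5-bis[(4-methoxybenzyl)oxy]pentan-3-ol | COc1ccc(COCCC(O)CCOCc2ccc(OC)cc2)cc1 | intermediate
3 | 1,5-bis[(4-methoxybenzyl)oxy]pentan-3-one | COc1ccc(COCCC(=O)CCOCc2ccc(OC)cc2)cc1 | intermediate
4 | ethyl 3-oxopentanoate | CCC(=O)CC(=O)OCC | starting material
5 | ethyl 2-(2-ethyl-1,3-dioxolan-2-yl)acetate | CCOC(=O)CC1(CC)OCCO1 | intermediate
6 | 2-(2-ethyl-1,3-dioxolan-2-yl)acetaldehyde | CCC1(CC=O)OCCO1 | intermediate
7 | (E)-enol borinate of 3 with two [(1S,2S,5R)-2-isopropyl-5-methylcyclohexyl]methyl groups on boron | COc1ccc(COC/C=C(/OB(C[C@H]2C[C@H](C)CC[C@H]2C(C)C)C[C@H]2C[C@H](C)CC[C@H]2C(C)C)CCOCc2ccc(OC)cc2)cc1 | intermediate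
8 | boron aldolate of 9 (O-dialkylboryl derivative at the new carbinol) | COc1ccc(COCCC(=O)[C@@H](COCc2ccc(OC)cc2)[C@@H](OB(C[C@H]2C[C@H](C)CC[C@H]2C(C)C)C[C@H]2C[C@H](C)CC[C@H]2C(C)C)CC2(CC)OCCO2)cc1 | intermediate
9 | (4S,5S)-6-(2-ethyl-1,3-dioxolan-2-yl)-5-hydroxy-1-[(4-methoxybenzyl)oxy]-4-{[(4-methoxybenzyl)oxy]methyl}hexan-3-one | COc1ccc(COCCC(=O)[C@@H](COCc2ccc(OC)cc2)[C@@H](O)CC2(CC)OCCO2)cc1 | intermediate
10 | (4S,5S)-6-(2-ethyl-1,3-dioxolan-2-yl)-1-[(4-methoxybenzyl)oxy]-4-{[(4-methoxybenzyl)oxy]methyl}-5-[(triethylsilyl)oxy]hexan-3-one | COc1ccc(COCCC(=O)[C@@H](COCc2ccc(OC)cc2)[C@@H](O[Si](CC)(CC)CC)CC2(CC)OCCO2)cc1 | intermediate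
11 | ethyl (S)-lactate, ethyl (2S)-2-hydroxypropanoate | C[C@H](O)C(=O)OCC | starting material
12 | ethyl (2S)-2-{[(trifluoromethyl)sulfonyl]oxy}propanoate | C[C@H](OS(=O)(=O)C(F)(F)F)C(=O)OCC | intermediate
13 | ethyl (2S,3Z)-2-methylpent-3-enoate | C/C=C\[C@H](C)C(=O)OCC | intermediate
14 | (2S,3Z)-2-methylpent-3-enal | C/C=C\[C@H](C)C=O | intermediate
15 | ethyl (2Z,4S,5Z)-2,4-dimethylhepta-2,5-dienoate | C/C=C\[C@H](C)/C=C(C)\C(=O)OCC | intermediate
16 | (2Z,4S,5Z)-2,4-dimethylhepta-2,5-dien-1-ol | C/C=C\[C@H](C)/C=C(C)\CO | intermediate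
17 | (2Z,4S,5Z)-2,4-dimethylhepta-2,5-dienal | C/C=C\[C@H](C)/C=C(C)\C=O | intermediate
18 | (E)-enol dicyclohexylborinate of 10 (enolised at C8, target numbering) | COc1ccc(COC/C=C(/OB(C2CCCCC2)C2CCCCC2)[C@@H](COCc2ccc(OC)cc2)[C@@H](O[Si](CC)(CC)CC)CC2(CC)OCCO2)cc1 | intermediate
19 | boron aldolate of 20 (9-O-dicyclohexylboryl derivative) | C/C=C\[C@H](C)/C=C(C)\[C@@H](OB(C1CCCCC1)C1CCCCC1)[C@@H](COCc1ccc(OC)cc1)C(=O)[C@@H](COCc1ccc(OC)cc1)[C@@H](O[Si](CC)(CC)CC)CC1(CC)OCCO1 | intermediate
20 | (5S,6S,8R,9S,10Z,12S,13Z)-3,3-(ethylenedioxy)-9-hydroxy-6,8-bis{[(4-methoxybenzyl)oxy]methyl}-10,12-dimethyl-5-[(triethylsilyl)oxy]pentadeca-10,13-dien-7-one | C/C=C\[C@H](C)/C=C(C)\[C@@H](O)[C@@H](COCc1ccc(OC)cc1)C(=O)[C@@H](COCc1ccc(OC)cc1)[C@@H](O[Si](CC)(CC)CC)CC1(CC)OCCO1 | intermediate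
21 | (5S,6S,8R,9S,10Z,12S,13Z)-5,9-dihydroxy-6,8-bis{[(4-methoxybenzyl)oxy]methyl}-10,12-dimethylpentadeca-10,13-diene-3,7-dione | C/C=C\[C@H](C)/C=C(C)\[C@@H](O)[C@@H](COCc1ccc(OC)cc1)C(=O)[C@@H](COCc1ccc(OC)cc1)[C@@H](O)CC(=O)CC | intermediate
22 | (5S,6S,8R,9S,10R,11S,12S,13Z)-10,11-epoxy-5,9-dihydroxy-6,8-bis{[(4-methoxybenzyl)oxy]methyl}-10,12-dimethylpentadec-13-ene-3,7-dione | C/C=C\[C@H](C)[C@@H]1O[C@]1(C)[C@@H](O)[C@@H](COCc1ccc(OC)cc1)C(=O)[C@@H](COCc1ccc(OC)cc1)[C@@H](O)CC(=O)CC | intermediate
23 | myriaporone 4 | C/C=C\[C@H](C)[C@@H]1O[C@]1(C)[C@@H](O)[C@@H](CO)C(=O)[C@@H](CO)[C@@H](O)CC(=O)CC | target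

## Step count and least certain steps

Total step count: 16. Longest linear sequence: 10 steps (11 → 12 → 13 → 14 → 15 → 16 → 17 → 20 → 21 → 22 → 23).

**Step 13 (key step).** The most likely failure is poor or inverted enolate-face selectivity. Both arms on C6 are oxygenated, so the assignment of the CH2OPMB arm to the aldehyde side and of the silyloxy arm to the far side rests on analogy, not on a direct precedent. A second, smaller concern is isomerisation of the (Z)-enal by the amine salt during a slow addition.

Fallback: replace 1,3-induction by reagent control. Ketone 10 is enolised with the antipode of the step 5 bromoborane (from (+)-menthone) and Et3N, giving the (E)-enol borinate of 10 with two [(1R,2R,5S)-2-isopropyl-5-methylcyclohexyl]methyl groups on boron F1. Addition of 17 gives the corresponding 9-O-boryl aldolate F2, and the same oxidative work-up gives 20. Because the C8/C9 pair is the mirror image of the C6/C5 pair, the antipode of the step 5 reagent is the matching one. The fallback sets out from 10 and 17 and comes back at 20.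

**Step 5.** The most likely failure is insufficient enantioselectivity, because this reagent class is only moderately selective with simple ketones and the sense with a β-alkoxy ketone is assumed. Any minor enantiomer becomes a separable diastereomer after step 13 but consumes 17.

Fallback: build C5 and C6 by hydrogenation and alkylation, setting out from 6 and coming back at 10.
- A Roskamp reaction of 6 with ethyl diazoacetate (SnCl2 cat.) gives ethyl 4-(2-ethyl-1,3-dioxolan-2-yl)-3-oxobutanoate F3.
- Noyori hydrogenation (H2, RuCl2[(S)-BINAP], divalent ruthenium) gives ethyl (3S)-4-(2-ethyl-1,3-dioxolan-2-yl)-3-hydroxybutanoate F4.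
- Fráter–Seebach alkylation of its dianion (LiN(i-Pr)2, then 4-methoxybenzyl chloromethyl ether) gives the anti product ethyl (2S,3S)-4-(2-ethyl-1,3-dioxolan-2-yl)-3-hydroxy-2-{[(4-methoxybenzyl)oxy]methyl}butanoate F5.
- Silylation (Et3SiOTf, 2,6-lutidine) gives ethyl (2S,3S)-4-(2-ethyl-1,3-dioxolan-2-yl)-2-{[(4-methoxybenzyl)oxy]methyl}-3-[(triethylsilyl)oxy]butanoate F6.
- MeNHOMe·HCl with i-PrMgCl gives (2S,3S)-4-(2-ethyl-1,3-dioxolan-2-yl)-N-methoxy-2-{[(4-methoxybenzyl)oxy]methyl}-N-methyl-3-[(triethylsilyl)oxy]butanamide F7.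
- CH2=CHMgBr gives (4S,5S)-6-(2-ethyl-1,3-dioxolan-2-yl)-4-{[(4-methoxybenzyl)oxy]methyl}-5-[(triethylsilyl)oxy]hex-1-en-3-one F8.
- PMe3-catalysed conjugate addition of 4-methoxybenzyl alcohol to F8 gives 10.

**Step 8.** The most likely failures are slow substitution by the less nucleophilic alkenyl cuprate, with reduction or elimination of the triflate competing, and partial racemisation of the doubly activated α-C–H of the product.

Fallback: make the C12 centre from a different chiral-pool ester, bypassing 11–13 and coming back at 14.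
- Commercial methyl (R)-3-hydroxy-2-methylpropanoate F9 is silylated (t-BuMe2SiCl, imidazole) to methyl (R)-3-[(tert-butyldimethylsilyl)oxy]-2-methylpropanoate F10.
- i-Bu2AlH at −78 °C gives (R)-3-[(tert-butyldimethylsilyl)oxy]-2-methylpropanal F11.
- A salt-free Wittig reaction (EtPPh3Br, NaN(SiMe3)2, −78 °C) gives tert-butyldimethyl{[(2S,3Z)-2-methylpent-3-en-1-yl]oxy}silane F12.
- Bu4NF gives (2S,3Z)-2-methylpent-3-en-1-ol F13.
- Buffered Dess–Martin oxidation of F13 gives 14.

**Step 15.** The most likely failures are competing epoxidation of the (13Z)-olefin and erosion of face selectivity, because in the reactive conformer the propenyl group on C12 lies on the same face as the C9 hydroxyl.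

Fallback: change from hydrogen-bond-directed peracid delivery to an alkoxide-templated epoxidation with Ti(Oi-Pr)4 and t-BuOOH (no tartrate) in CH2Cl2 at −20 °C. The peroxide is bound to the titanium alkoxide of C9–OH, so only the allylic olefin can react, and this system also gives the threo product under allylic 1,3-strain. It sets out from 21 and comes back at 22 and makes no new compound.

**Step 16.** The most likely failures are oxidative cyclisation of a PMB ether onto the neighbouring C5 or C9 hydroxyl (4-methoxybenzylidene acetal formation) and opening of the epoxy alcohol by the acidic hydroquinone.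

Fallback: remove the PMB groups before the oxirane exists. Compound 21 is treated with DDQ in wet buffered CH2Cl2 to give (5S,6S,8R,9S,10Z,12S,13Z)-5,9-dihydroxy-6,8-bis(hydroxymethyl)-10,12-dimethylpentadeca-10,13-diene-3,7-dione F14. Any acetal formed can be hydrolysed with mild acid at this stage, which has no oxirane. Hydroxyl-directed epoxidation of F14 with buffered mCPBA then gives 23 as the last step. The fallback sets out from 21 and comes back at 23.

## Further compounds

F1 | step 13 | (E)-enol borinate of 10 with two [(1R,2R,5S)-2-isopropyl-5-methylcyclohexyl]methyl groups on boron | COc1ccc(COC/C=C(/OB(C[C@@H]2C[C@@H](C)CC[C@@H]2C(C)C)C[C@@H]2C[C@@H](C)CC[C@@H]2C(C)C)[C@@H](COCc2ccc(OC)cc2)[C@@H](O[Si](CC)(CC)CC)CC2(CC)OCCO2)cc1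
F2 | step 13 | 9-O-boryl aldolate of 20 with the same two ligands on boron | C/C=C\[C@H](C)/C=C(C)\[C@@H](OB(C[C@@H]1C[C@@H](C)CC[C@@H]1C(C)C)C[C@@H]1C[C@@H](C)CC[C@@H]1C(C)C)[C@@H](COCc1ccc(OC)cc1)C(=O)[C@@H](COCc1ccc(OC)cc1)[C@@H](O[Si](CC)(CC)CC)CC1(CC)OCCO1
F3 | step 5 | ethyl 4-(2-ethyl-1,3-dioxolan-2-yl)-3-oxobutanoate | CCOC(=O)CC(=O)CC1(CC)OCCO1
F4 | step 5 | ethyl (3S)-4-(2-ethyl-1,3-dioxolan-2-yl)-3-hydroxybutanoate | CCOC(=O)C[C@@H](O)CC1(CC)OCCO1
F5 | step 5 | ethyl (2S,3S)-4-(2-ethyl-1,3-dioxolan-2-yl)-3-hydroxy-2-{[(4-methoxybenzyl)oxy]methyl}butanoate | CCOC(=O)[C@@H](COCc1ccc(OC)cc1)[C@@H](O)CC1(CC)OCCO1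
F6 | step 5 | ethyl (2S,3S)-4-(2-ethyl-1,3-dioxolan-2-yl)-2-{[(4-methoxybenzyl)oxy]methyl}-3-[(triethylsilyl)oxy]butanoate | CCOC(=O)[C@@H](COCc1ccc(OC)cc1)[C@@H](O[Si](CC)(CC)CC)CC1(CC)OCCO1
F7 | step 5 | (2S,3S)-4-(2-ethyl-1,3-dioxolan-2-yl)-N-methoxy-2-{[(4-methoxybenzyl)oxy]methyl}-N-methyl-3-[(triethylsilyl)oxy]butanamide | CON(C)C(=O)[C@@H](COCc1ccc(OC)cc1)[C@@H](O[Si](CC)(CC)CC)CC1(CC)OCCO1
F8 | step 5 | (4S,5S)-6-(2-ethyl-1,3-dioxolan-2-yl)-4-{[(4-methoxybenzyl)oxy]methyl}-5-[(triethylsilyl)oxy]hex-1-en-3-one | C=CC(=O)[C@@H](COCc1ccc(OC)cc1)[C@@H](O[Si](CC)(CC)CC)CC1(CC)OCCO1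
F9 | step 8 | methyl (R)-3-hydroxy-2-methylpropanoate | COC(=O)[C@H](C)CO
F10 | step 8 | methyl (R)-3-[(tert-butyldimethylsilyl)oxy]-2-methylpropanoate | COC(=O)[C@H](C)CO[Si](C)(C)C(C)(C)C
F11 | step 8 | (R)-3-[(tert-butyldimethylsilyl)oxy]-2-methylpropanal | O=C[C@H](C)CO[Si](C)(C)C(C)(C)C
F12 | step 8 | tert-butyldimethyl{[(2S,3Z)-2-methylpent-3-en-1-yl]oxy}silane | C/C=C\[C@H](C)CO[Si](C)(C)C(C)(C)C
F13 | step 8 | (2S,3Z)-2-methylpent-3-en-1-ol | C/C=C\[C@H](C)CO
F0 | step 15 | none | none
F14 | step 16 | (5S,6S,8R,9S,10Z,12S,13Z)-5,9-dihydroxy-6,8-bis(hydroxymethyl)-10,12-dimethylpentadeca-10,13-diene-3,7-dione | C/C=C\[C@H](C)/C=C(C)\[C@@H](O)[C@@H](CO)C(=O)[C@@H](CO)[C@@H](O)CC(=O)CC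
A1 | alternative 1 | (2R,3S,4Z,6S,7Z)-2-{[(4-methoxybenzyl)oxy]methyl}-4,6-dimethylnona-4,7-diene-1,3-diol | C/C=C\[C@H](C)/C=C(C)\[C@@H](O)[C@@H](COCc1ccc(OC)cc1)CO
A2 | alternative 2 | 1,1-diphenylsilinan-4-one (1,1-diphenyl-1-silacyclohexan-4-one) | O=C1CC[Si](CC1)(c1ccccc1)c1ccccc1
A3 | alternative 2 | 3,5-trans bis-aldol of A2 (anti, trans, anti; C8 and C9 as in the target, C5 and C6 inverted) | C/C=C\[C@H](C)/C=C(C)\[C@@H](O)[C@H]1C[Si](c2ccccc2)(c2ccccc2)C[C@@H](C1=O)[C@H](O)CC1(CC)OCCO1
A4 | alternative 3 | 4,5-dihydroisoxazole with C7 as ring C3, C8 (CH2OPMB) as ring C4 and C9 (dienyl) as ring C5 | C/C=C\[C@H](C)/C=C(C)\[C@H]1ON=C([C@@H]1COCc1ccc(OC)cc1)[C@@H](COCc1ccc(OC)cc1)[C@@H](O[Si](CC)(CC)CC)CC1(CC)OCCO1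
A5 | alternative 3 | (2S,3S)-4-(2-ethyl-1,3-dioxolan-2-yl)-2-{[(4-methoxybenzyl)oxy]methyl}-3-[(triethylsilyl)oxy]butanenitrile oxide | [O-][N+]#C[C@@H](COCc1ccc(OC)cc1)[C@@H](O[Si](CC)(CC)CC)CC1(CC)OCCO1
A6 | alternative 3 | (2E,4Z,6S,7Z)-1-[(4-methoxybenzyl)oxy]-4,6-dimethylnona-2,4,7-triene | C/C=C\[C@H](C)/C=C(C)\C=C\COCc1ccc(OC)cc1
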